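**Retrosynthetic overview**

1. Locants for the dienone ring of the target: C1 (ring C=O), C2 (bears hexanoyl), C3 (enol carbon), C4 (quaternary, Me/prenyl), C5 (enol carbon), C6 (bears the arylmethyl group). The enabling feature is that this ring is a β-triketone: C3 is a ketone carbon with α-carbons C2 and C4, and C5–C6–C1 is a 2-substituted malonyl unit, so C4–C5 and C1–C2 are both enolate-plus-acyl (Claisen-type) bonds.
2. Two neighbouring groups allow temporary rings. The phenol OH ortho to the CH2 bridge lactonises onto C1 (dihydrocoumarin, ring B), and the hexanoyl oxygen is tied as an allylic ether to the prenyl carbon next to C4 (2,3-dihydro-4H-pyran-4-one, ring A).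
3. Ring A carries the future prenyl CH2 as a carbinol stereocentre (Evans aldol). It fixes the site (C4, not the pentyl α-carbon) and the face of the C4–C5 acylation, and both epimers at the methyl-bearing carbon of ring A funnel through one planar dienolate. The controlling centre is then erased by palladium-catalysed hydride delivery, leaving C4 as the only stereocentre.
4. Order of ring formation: ring A (step 4) and ring B (step 8) are made separately. In step 10 the C4–C5 bond is formed, rings A and B are opened, and the trione ring is closed at C2 onto C1 by a Claisen (Dieckmann) cyclisation that copies the ring closure of acylphloroglucinol biosynthesis.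

Key step: step 10

Assumption: the target is named and drawn as the dienone tautomer of the given SMILES (all enol tautomers share the one quaternary stereocentre); 1-(2,4,6-trihydroxyphenyl)butan-1-one and (R)-4-benzyl-3-propanoyl-1,3-oxazolidin-2-one are taken as purchasable.

**Route**

Step 1
Reactants: 1 (R)-4-benzyl-3-propanoyl-1,3-oxazolidin-2-one; 2 3-methylbut-2-enal
Product: 4 (R)-4-benzyl-3-[(2R,3S)-3-hydroxy-2,5-dimethylhex-4-enoyl]-1,3-oxazolidin-2-one, via boron enolate 3 (not isolated)
Conditions: Bu2BOTf, i-Pr2NEt, CH2Cl2, 0 °C; 2, −78 → 0 °C; pH 7 buffer, MeOH, H2O2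
Reagents that add atoms: none
Why: Evans syn-aldol reaction, in which the (Z)-boron enolate 3 adds to the enal through a closed Zimmerman–Traxler transition state and the (R)-benzyl auxiliary exposes one enolate face, setting the (3S) carbinol centre (the only one that matters later) together with the (2R) methyl centre.

Step 2
Reactants: 4 (R)-4-benzyl-3-[(2R,3S)-3-hydroxy-2,5-dimethylhex-4-enoyl]-1,3-oxazolidin-2-one
Product: 5 (2R,3S)-3-hydroxy-N-methoxy-N,2,5-trimethylhex-4-enamide
Conditions: MeNHOMe·HCl, AlMe3, CH2Cl2, −10 → 23 °C; 1 M HCl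
Reagents that add atoms: N,O-dimethylhydroxylamine hydrochloride, CNOC.Cl
Why: Weinreb amide formation by aluminium-amide transamidation of the imide, assisted by the free β-hydroxyl, should cleave the auxiliary without touching the carbinol centre or the trisubstituted alkene.

Step 3
Reactants: 5 (2R,3S)-3-hydroxy-N-methoxy-N,2,5-trimethylhex-4-enamide; 6 hept-1-yne
Product: 8 (4S,5R)-4-hydroxy-2,5-dimethyltridec-2-en-7-yn-6-one, via heptynyllithium 7 (not isolated)
Conditions: 6 (3 equiv), n-BuLi, THF, −78 °C; then 5, −78 → −20 °C; aq. NH4Cl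
Reagents that add atoms: none
Why: Weinreb ketone synthesis, in which excess 7 first deprotonates the hydroxyl and then adds once to the amide, the chelated tetrahedral adduct keeping the ketone masked until the quench so that over-addition and retro-aldol cleavage should be avoided at low temperature.

Step 4
Reactants: 8 (4S,5R)-4-hydroxy-2,5-dimethyltridec-2-en-7-yn-6-one
Product: 9 (2S,3R)-3-methyl-2-(2-methylprop-1-en-1-yl)-6-pentyl-2,3-dihydro-4H-pyran-4-one
Conditions: Ph3PAuCl (2 mol %), AgOTf (2 mol %), CH2Cl2, 23 °C
Reagents that add atoms: none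
Why: π-Acid-catalysed 6-endo-dig cycloisomerisation (intramolecular hydroalkoxylation of the ynone) should close ring A and leave the carbinol centre, now C-2 of the pyranone, untouched, while the configuration of the methyl-bearing carbon is of no consequence.

Step 5
Reactants: 10 1-(2,4,6-trihydroxyphenyl)butan-1-one
Product: 11 1-(2,6-dihydroxy-4-methoxyphenyl)butan-1-one
Conditions: Me2SO4 (1.0 equiv), K2CO3, acetone, 23 °C
Reagents that add atoms: dimethyl sulfate, COS(=O)(=O)OC
Why: Williamson etherification should be selective for the para hydroxyl because the two ortho hydroxyls are hydrogen-bonded to the ketone and less nucleophilic.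

Step 6
Reactants: 11 1-(2,6-dihydroxy-4-methoxyphenyl)butan-1-one
Product: 12 1-[2-hydroxy-4-methoxy-6-(prop-2-en-1-yloxy)phenyl]butan-1-one
Conditions: allyl bromide (1.05 equiv), K2CO3, DMF, 40 °C
Reagents that add atoms: allyl bromide, C=CCBr
Why: Williamson mono-allylation, in which the two hydroxyls are equivalent and the one that remains after the first alkylation is strongly chelated to the carbonyl, so that the second alkylation should be slow.

Step 7
Reactants: 12 1-[2-hydroxy-4-methoxy-6-(prop-2-en-1-yloxy)phenyl]butan-1-one
Product: 14 3-butanoyl-2-hydroxy-6-methoxy-4-(prop-2-en-1-yloxy)benzaldehyde, via hydroxymethylphenol 13 (not isolated)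
Conditions: MgCl2, Et3N, (CH2O)n, MeCN, 80 °C; 1 M HCl
Reagents that add atoms: paraformaldehyde (as formaldehyde), C=O
Why: Casnati–Skattebøl ortho-formylation, in which the magnesium phenoxide delivers formaldehyde to the only free ortho carbon and a second formaldehyde oxidises the benzylic alkoxide of 13 by hydride transfer.

Step 8
Reactants: 14 3-butanoyl-2-hydroxy-6-methoxy-4-(prop-2-en-1-yloxy)benzaldehyde; 15 2,2-dimethyl-1,3-dioxane-4,6-dione (Meldrum's acid)
Product: 18 8-butanoyl-5-methoxy-2-oxo-7-(prop-2-en-1-yloxy)chromane-3-carboxylic acid (racemic), via arylidene Meldrum's acid 16 (not isolated), via benzyl Meldrum's acid 17 (not isolated)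
Conditions: Hantzsch ester (1.1 equiv), L-proline (10 mol %), EtOH, 23 °C
Reagents that add atoms: none
Why: Three-component reductive alkylation, in which proline-catalysed Knoevenagel condensation gives 16, the Hantzsch ester reduces this very electrophilic alkene to 17, and the neighbouring phenol opens the Meldrum's acid ring with loss of acetone to close ring B.

Step 9
Reactants: 18 8-butanoyl-5-methoxy-2-oxo-7-(prop-2-en-1-yloxy)chromane-3-carboxylic acid
Product: 19 8-butanoyl-5-methoxy-2-oxo-7-(prop-2-en-1-yloxy)chromane-3-carbonyl chloride (racemic, used crude)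
Conditions: (COCl)2, DMF (cat.), CH2Cl2, 0 °C
Reagents that add atoms: oxalyl chloride, O=C(Cl)C(Cl)=O
Why: Vilsmeier-type (DMF-catalysed) conversion of the acid into the acid chloride under neutral conditions, to which the aryl-ester lactone and the allyl ether should be inert.

Step 10
Reactants: 9 (2S,3R)-3-methyl-2-(2-methylprop-1-en-1-yl)-6-pentyl-2,3-dihydro-4H-pyran-4-one; 19 8-butanoyl-5-methoxy-2-oxo-7-(prop-2-en-1-yloxy)chromane-3-carbonyl chloride
Product: 24 (4R)-6-[(3-butanoyl-2,4-dihydroxy-6-methoxyphenyl)methyl]-2-hexanoyl-3,5-dihydroxy-4-methyl-4-(3-methylbut-2-en-1-yl)cyclohexa-2,5-dien-1-one, via lithium dienolate 20 (not isolated), via acylketene 21 (not isolated), via acylated dihydropyranone 22 (not isolated), via triketo lactone 23 (not isolated)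
Conditions: one flask: LiTMP (lithium 2,2,6,6-tetramethylpiperidide, 2.1 equiv), THF–toluene, −78 °C; 19; then AcOH, Pd(PPh3)4 (5 mol %), Bu3SnH (2.3 equiv), −78 → 23 °C; then DBU, 23 °C; 1 M HCl
Reagents that add atoms: none
Why: LiTMP removes the proton at the methyl-bearing α′-carbon of 9 (kinetic enolisation of a vinylogous ester; both epimers give the planar dienolate 20) and dehydrochlorinates 19 to the acylketene 21, and 20 adds to 21 through carbon (Stork–Danheiser-type α′-acylation), which forms the C4–C5 bond and gives 22 after the AcOH quench. Pd(PPh3)4 then ionises both allylic C–O bonds (Tsuji–Trost-type, the pyranone oxygen leaving as a 1,3-diketone enolate and the aryl oxygen as a phenoxide) and Bu3SnH transfers hydride to the less substituted allyl terminus (palladium-catalysed hydrostannolysis of allylic C–O bonds), so that the carbinol carbon becomes the prenyl CH2, the ring oxygen becomes the hexanoyl carbonyl and 23 is formed. DBU finally induces a Dieckmann condensation, a 6-exo-trig closure with the enolate double bond exocyclic to the new ring, in which the central carbon of the freed 1,3-diketone attacks the lactone carbonyl to form the C1–C2 bond and release the ortho phenol; this Claisen closure onto the acyl-bearing carbon is the ring-forming event of acylphloroglucinol biosynthesis. The quaternary centre is set in the acylation by 1,2-induction: on the flat dienolate the 2-methylprop-1-enyl group on the neighbouring carbinol carbon stands pseudo-axial and 21 should enter from the opposite face, and because that carbinol carbon is afterwards reduced to CH2 the controlling centre leaves no trace. The step needs site selectivity for C4 over the α-carbon of the pentyl chain (secured by the vinylogous ester, which allows only α′-deprotonation under kinetic control, and in the ring closure by ring size, since only C2 reaches the lactone carbonyl through a six-membered transition state), C- over O-acylation (lithium enolate in a weakly polar medium with a ketene as electrophile) and hydride delivery to the secondary allyl terminus (tin hydride in AcOH-buffered medium and not formate, the acid keeping the enolates protonated so that they do not capture the allyl complex).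

**Compound list**

1 | (R)-4-benzyl-3-propanoyl-1,3-oxazolidin-2-one | O=C1OC[C@@H](Cc2ccccc2)N1C(=O)CC | starting material
2 | 3-methylbut-2-enal | CC(C)=CC=O | starting material
3 | (Z)-dibutylboron enolate of 1 (formed in the flask) | O=C1OC[C@@H](Cc2ccccc2)N1/C(OB(CCCC)CCCC)=C/C | intermediate
4 | (R)-4-benzyl-3-[(2R,3S)-3-hydroxy-2,5-dimethylhex-4-enoyl]-1,3-oxazolidin-2-one | O=C1OC[C@@H](Cc2ccccc2)N1C(=O)[C@H](C)[C@@H](O)C=C(C)C | intermediate
5 | (2R,3S)-3-hydroxy-N-methoxy-N,2,5-trimethylhex-4-enamide | CON(C)C(=O)[C@H](C)[C@@H](O)C=C(C)C | intermediate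
6 | hept-1-yne | CCCCCC#C | starting material
7 | hept-1-yn-1-yllithium (formed in the flask) | [Li]C#CCCCCC | intermediate
8 | (4S,5R)-4-hydroxy-2,5-dimethyltridec-2-en-7-yn-6-one | CCCCCC#CC(=O)[C@H](C)[C@@H](O)C=C(C)C | intermediate
9 | (2S,3R)-3-methyl-2-(2-methylprop-1-en-1-yl)-6-pentyl-2,3-dihydro-4H-pyran-4-one | CCCCCC1=CC(=O)[C@H](C)[C@H](C=C(C)C)O1 | intermediate
10 | 1-(2,4,6-trihydroxyphenyl)butan-1-one | CCCC(=O)c1c(O)cc(O)cc1O | starting material
11 | 1-(2,6-dihydroxy-4-methoxyphenyl)butan-1-one | CCCC(=O)c1c(O)cc(OC)cc1O | intermediate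
12 | 1-[2-hydroxy-4-methoxy-6-(prop-2-en-1-yloxy)phenyl]butan-1-one | CCCC(=O)c1c(O)cc(OC)cc1OCC=C | intermediate
13 | 1-[2-hydroxy-3-(hydroxymethyl)-4-methoxy-6-(prop-2-en-1-yloxy)phenyl]butan-1-one (formed in the flask) | CCCC(=O)c1c(OCC=C)cc(OC)c(CO)c1O | intermediate
14 | 3-butanoyl-2-hydroxy-6-methoxy-4-(prop-2-en-1-yloxy)benzaldehyde | CCCC(=O)c1c(OCC=C)cc(OC)c(C=O)c1O | intermediate
15 | 2,2-dimethyl-1,3-dioxane-4,6-dione (Meldrum's acid) | CC1(C)OC(=O)CC(=O)O1 | starting material
16 | 5-{[3-butanoyl-2-hydroxy-6-methoxy-4-(prop-2-en-1-yloxy)phenyl]methylidene}-2,2-dimethyl-1,3-dioxane-4,6-dione (formed in the flask) | CCCC(=O)c1c(OCC=C)cc(OC)c(C=C2C(=O)OC(C)(C)OC2=O)c1O | intermediate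
17 | 5-{[3-butanoyl-2-hydroxy-6-methoxy-4-(prop-2-en-1-yloxy)phenyl]methyl}-2,2-dimethyl-1,3-dioxane-4,6-dione (formed in the flask) | CCCC(=O)c1c(OCC=C)cc(OC)c(CC2C(=O)OC(C)(C)OC2=O)c1O | intermediate
18 | 8-butanoyl-5-methoxy-2-oxo-7-(prop-2-en-1-yloxy)chromane-3-carboxylic acid (racemic) | CCCC(=O)c1c(OCC=C)cc(OC)c2CC(C(=O)O)C(=O)Oc12 | intermediate
19 | 8-butanoyl-5-methoxy-2-oxo-7-(prop-2-en-1-yloxy)chromane-3-carbonyl chloride (racemic) | CCCC(=O)c1c(OCC=C)cc(OC)c2CC(C(Cl)=O)C(=O)Oc12 | intermediate
20 | lithium (2S)-3-methyl-2-(2-methylprop-1-en-1-yl)-6-pentyl-2H-pyran-4-olate (formed in the flask) | CCCCCC1=CC([O-])=C(C)[C@H](C=C(C)C)O1.[Li+] | intermediate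
21 | 8-butanoyl-5-methoxy-3-(oxomethylidene)-7-(prop-2-en-1-yloxy)chroman-2-one (formed in the flask) | CCCC(=O)c1c(OCC=C)cc(OC)c2CC(=C=O)C(=O)Oc12 | intermediate
22 | 8-butanoyl-5-methoxy-3-{[(2S,3S)-3-methyl-2-(2-methylprop-1-en-1-yl)-4-oxo-6-pentyl-3,4-dihydro-2H-pyran-3-yl]carbonyl}-7-(prop-2-en-1-yloxy)chroman-2-one (chromanone C-3 unassigned; formed in the flask) | CCCCCC1=CC(=O)[C@@](C)(C(=O)C2Cc3c(OC)cc(OCC=C)c(C(=O)CCC)c3OC2=O)[C@H](C=C(C)C)O1 | intermediate
23 | 8-butanoyl-7-hydroxy-5-methoxy-3-[(2S)-2-methyl-2-(3-methylbut-2-en-1-yl)-3,5-dioxodecanoyl]chroman-2-one (chromanone C-3 unassigned; formed in the flask) | CCCCCC(=O)CC(=O)[C@](C)(CC=C(C)C)C(=O)C1Cc2c(OC)cc(O)c(C(=O)CCC)c2OC1=O | intermediate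
24 | (4R)-6-[(3-butanoyl-2,4-dihydroxy-6-methoxyphenyl)methyl]-2-hexanoyl-3,5-dihydroxy-4-methyl-4-(3-methylbut-2-en-1-yl)cyclohexa-2,5-dien-1-one | CCCCCC(=O)C1=C(O)[C@](C)(CC=C(C)C)C(O)=C(Cc2c(OC)cc(O)c(C(=O)CCC)c2O)C1=O | target

**Step count and risks**

Total step count: 10. Longest linear sequence: 6 steps (steps 5 to 10); the other branch is steps 1 to 4 followed by step 10.

Steps most likely to fail:

Step 10. Proton transfer from the acidic acid chloride to the dienolate and O-acylation at the crowded enolate carbon can compete with C-acylation, and in the one-flask sequence the allyl–palladium intermediate can be captured by internal carbon nucleophiles before hydride transfer. The fallback uses an acyl donor without an acidic C–H at the coumarin oxidation level and isolates the acylation product; it sets out from 14 (with 15) and 9 and returns to the route at 23. Knoevenagel condensation–lactonisation of 14 with 15 (piperidinium acetate, EtOH, 60 °C) should give 8-butanoyl-5-methoxy-2-oxo-7-(prop-2-en-1-yloxy)-2H-chromene-3-carboxylic acid F1, and (COCl)2 with catalytic DMF the corresponding acid chloride F2. Dienolate 20, made from 9 with only one equivalent of LiTMP, is acylated by F2 at −78 °C to the 3-acylcoumarin F3, which is isolated. Pd(PPh3)4, Bu3SnH (3.3 equiv) and AcOH then reduce the doubly activated coumarin alkene by conjugate hydride transfer, open ring A and remove the allyl ether to give 23, which is cyclised with DBU to 24 as in step 10.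

Step 8. Lactonisation of the Knoevenagel adduct to the aromatic coumarin can outrun hydride transfer (the coumarin resists the Hantzsch ester), and the malonic half-ester can lose CO2 on warming. The fallback enters at the CH2 oxidation level through an ortho-quinone methide, so that no aldehyde and no reduction are needed; it sets out from 12 and returns at 18. Aminomethylation of 12 ortho to the free hydroxyl with Eschenmoser's salt (CH2Cl2, 23 °C) should give the Mannich base 1-[3-[(dimethylamino)methyl]-2-hydroxy-4-methoxy-6-(prop-2-en-1-yloxy)phenyl]butan-1-one F4. Warming F4 with 15 (MeCN, 60 °C) expels dimethylamine, 15 adds to the ortho-quinone methide in a Michael reaction, and lactonisation with loss of acetone gives 18.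

Step 4. Lewis-acid ionisation of the allylic carbinol (loss of configuration at the controlling centre, allylic transposition or elimination) can compete with alkyne activation. The fallback replaces π-acid catalysis by an amine addition–elimination sequence; it sets out from 8 and returns at 9. Conjugate addition of Et2NH to the ynone (EtOH, 23 °C) should give the enaminone (4S,5R,7E)-8-(diethylamino)-4-hydroxy-2,5-dimethyltrideca-2,7-dien-6-one F5, and on silica gel or with a trace of AcOH in CH2Cl2 the hydroxyl displaces diethylamine by addition–elimination to close ring A and give 9.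

**Further compounds**

F1 | step 10 | 8-butanoyl-5-methoxy-2-oxo-7-(prop-2-en-1-yloxy)-2H-chromene-3-carboxylic acid | CCCC(=O)c1c(OCC=C)cc(OC)c2C=C(C(=O)O)C(=O)Oc12
F2 | step 10 | 8-butanoyl-5-methoxy-2-oxo-7-(prop-2-en-1-yloxy)-2H-chromene-3-carbonyl chloride | CCCC(=O)c1c(OCC=C)cc(OC)c2C=C(C(Cl)=O)C(=O)Oc12
F3 | step 10 | 8-butanoyl-5-methoxy-3-{[(2S,3S)-3-methyl-2-(2-methylprop-1-en-1-yl)-4-oxo-6-pentyl-3,4-dihydro-2H-pyran-3-yl]carbonyl}-7-(prop-2-en-1-yloxy)-2H-chromen-2-one | CCCCCC1=CC(=O)[C@@](C)(C(=O)C2=Cc3c(OC)cc(OCC=C)c(C(=O)CCC)c3OC2=O)[C@H](C=C(C)C)O1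
F4 | step 8 | 1-[3-[(dimethylamino)methyl]-2-hydroxy-4-methoxy-6-(prop-2-en-1-yloxy)phenyl]butan-1-one | CCCC(=O)c1c(OCC=C)cc(OC)c(CN(C)C)c1O
F5 | step 4 | (4S,5R,7E)-8-(diethylamino)-4-hydroxy-2,5-dimethyltrideca-2,7-dien-6-one | CCCCC/C(N(CC)CC)=C\C(=O)[C@H](C)[C@@H](O)C=C(C)C
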